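The readings were generated by integration with made-up constants, and the scatter is random.

**The number.** In the north run 41.2 % of the starting material (S) stands as open dimer at 25.0 s, with 3.5 % still free. I want to know what 0.050 M instead of 0.025 M, with the same protic impurity, does to that share.

| setting | north | oak | birch | cedar |
|---|---|---|---|---|
| starting material | 0.025 M | 0.050 M | 0.050 M | 0.050 M |
| protic impurity | 0.025 M | 0.0250 M | 0.0250 M | 0.0250 M |
| temperature | 35 °C | 35 °C | 50 °C | 65 °C |
| remark | run made earlier |  |  |  |
| time |  | 2.0 min | 2.0 min | 2.0 min |

north run (percent of the starting material charged)

| time / s | open dimer / % | starting material / % | ring / % |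
|---|---|---|---|
| 10.0 | 39.0 | 17.2 | 22.9 |
| 15.0 | 40.1 | 9.7 | 26.9 |
| 25.0 | 41.2 | 3.5 | 30.3 |

(each reading ± 0.3 percentage points)

- which of these there is most of at the end, counted by the starting material in it, oak (starting material / ring / open dimer)
- which of these there is most of at the end, counted by the starting material in it, birch (starting material / ring / open dimer)
- which of these there is most of at the end, counted by the starting material in it, cedar (starting material / ring / open dimer)
- final amount of the leader among these, as a percentage of the starting material charged, in oak
- final amount of the leader among these, as a percentage of the starting material charged, in birch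
- final amount of the leader among these, as a percentage of the starting material charged, in cedar

- percentages count the starting material that a species holds: one open dimer counts as two
- a reading or a percentage of ring counts all its forms, free or not
- the earlier runs do not show what temperature does; that part of a forecast is a guess
- a reading of starting material is of its free form alone

**First try.** The part of north that is neither free S nor open dimer is 55.3 %, so open dimer stands to it as 0.745. Scaling that ratio with the charge gives oak 59.8 % of open dimer. But the ratio does not hold still: between the last two readings open dimer takes 17.7 % of the S lost, less than the 42.7 % taken over the whole run. I take that for a path that needs two S, which fades as S falls.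

**Better measure.** Let x be the rate at which dimer formation uses S at the start over the rate of the first-order paths together, a selectivity factor. If those paths stay first order in S, then with a fraction s of S left the open dimer fraction Q obeys x = ln[(1 + x)/(1 + xs)]/(1 − s − Q). For north's last reading I put in x = 2 and get 1.86, and going round again gives 1.79. The steps shrink steadily, and summing them ends near 1.69. So c* = 0.0148 M, read from north at 35 °C with 0.025 M of protic impurity, is the crossover charge, the charge at which the two kinds of path use S equally at the start.

**Oak.** There x = 3.39. North's S halves in about 6.80 s late in the run, and 2.0 min is far longer, so for this estimate of oak I set s to zero. Open dimer comes to 56.3 %. If ring keeps its north part of the remainder, my estimate for oak is 23.9 % of ring, less than the open dimer. How far warming moves c* I cannot read from these runs.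

**Forecast.** It names open dimer, open dimer and open dimer for oak, birch and cedar, at 57 %, 52 % and 46 %, against my 56.3 % for oak. For the warmer flasks it reasons: “Warming probably favours the unimolecular paths”.

**Result.** Oak ends with 55.8 % of open dimer, birch with 47.4 % of ring and cedar with 67.6 % of ring. In cedar, just after the start, ring formation uses S at 0.81 of the rate of dimer formation. Cedar's 27.7 % of open dimer, put through the same rounds from x = 1, gives 0.959, then 0.930, ending near 0.863. So c* in cedar reads 0.0579 M, 3.91 times its north value.

    starting material → ring (k = 0.0550 s⁻¹, Ea = 93.0 kJ mol⁻¹)
    2 starting material → open dimer (k = 3.50 M⁻¹ s⁻¹, Ea = 47.0 kJ mol⁻¹)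
    starting material + protic impurity → quenched substrate (k = 0.580 M⁻¹ s⁻¹, Ea = 56.0 kJ mol⁻¹)
    starting material + ring ⇌ idle adduct, settled at all times (K = 4.50 M⁻¹, ΔH = 1.00 kJ mol⁻¹)
    starting material ⇌ dormant form (K = 16.0, k = 0.0360 s⁻¹, Ea = 80.0 kJ mol⁻¹, ΔH = −26.0 kJ mol⁻¹)
    (constants at 35 °C)

**Neighbour.** A flask like cedar with 0.12 M of S has x = 2.07, which gives 45.8 % of open dimer. The computed flask gives 45.1 %.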